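**Retrosynthetic overview**
- Last bonds: the two enol-ester C–O bonds, joining atromentin to two (2Z,4S,5S)-4,5-epoxyhex-2-enoyl units without phenol protection.
- Atromentin: both aryl–quinone C–C bonds are made in one operation from 2,5-dihydroxy-1,4-benzoquinone and two molecules of phenol. The quinone α-carbons, normally nucleophilic, are made electrophilic as a bis(phenyliodonium) ylide and are attacked by the para carbon of phenol (key step).
- Acyl unit: the Z-alkene comes from semihydrogenation of an epoxy-ynoate. Its C3–C4 bond comes from the propiolate C3 anion and (R)-2-chloropropanal; the chlorohydrin then closes to the trans-epoxide.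
- Rings: the quinone and benzene rings are bought intact; only the two oxiranes are formed, before the esterification.

Assumption: the SMILES is read as atromentin esterified on both quinone-ring hydroxyls by (2Z,4S,5S)-4,5-epoxyhex-2-enoic acid (trans-oxirane, both oxirane carbons S in each chain).

**Route**

Step 1
Reactants: 1 2,5-dihydroxy-1,4-benzoquinone
Product: 2 2,5-dioxido-3,6-bis(phenyliodonio)-1,4-benzoquinone (bis-phenyliodonium ylide)
Conditions: PhI(OAc)2 (2.1 equiv), CH2Cl2, rt, 3 h, dark; filter the precipitate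
Reagents that add atoms: (diacetoxyiodo)benzene, CC(=O)OI(OC(C)=O)c1ccccc1
Why: Iodonium ylide formation, in which the two enolic α-carbons of the bis-vinylogous acid each attack trivalent iodine of one molecule of PhI(OAc)2 with loss of acetic acid, as cyclic 1,3-diones and 2-hydroxynaphthoquinone do, and the zwitterion precipitates.

Step 2
Reactants: 2 2,5-dioxido-3,6-bis(phenyliodonio)-1,4-benzoquinone; 3 phenol
Product: 4 atromentin [2,5-dihydroxy-3,6-bis(4-hydroxyphenyl)-1,4-benzoquinone]
Conditions: phenol (20 equiv), BF3·OEt2 (0.3 equiv), CH2Cl2/(CF3)2CHOH 4:1, 0 °C to rt; extract into aq NaHCO3, re-acidify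
Reagents that add atoms: phenol, Oc1ccccc1 (the second molecule of 3: one phenol is joined to each of the two ylide carbons of 2)
Why: Proposed new method: complexation of the oxido oxygen by BF3 turns each ylide carbon of 2 into a 2-hydroxy-3-(phenyliodonio)quinone, an enolonium equivalent in which the normally nucleophilic quinone α-carbon is the electrophile, and the para carbon of phenol (also a nucleophile, C-selective in the hydrogen-bonding fluoro-alcohol) attacks it by addition–elimination with iodobenzene as nucleofuge and then rearomatises, at both ylide carbons in turn so that one molecule of 2 takes up two of phenol and releases two of iodobenzene, the closest known reaction type being the BF3-mediated Friedel–Crafts-type C-arylation of electron-rich arenes by phenyliodonium ylides of 2-hydroxy-1,4-naphthoquinone and cyclic 1,3-diones.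

Step 3
Reactants: 5 methyl (2R)-2-chloropropanoate; 6 propiolic acid
Product: 10 lithium 3-[(2S,3S)-3-methyloxiran-2-yl]prop-2-ynoate, via (2R)-2-chloropropanal 7 (not isolated), via dilithium propiolate 8 (not isolated), via dilithium (4S,5R)-5-chloro-4-oxidohex-2-ynoate 9 (not isolated)
Conditions: 5 (1.2 equiv), i-Bu2AlH (1.05 equiv), CH2Cl2, −78 °C; aq KNaC4H4O6, dry, use the cold solution of 7 at once; 6, n-BuLi (2.0 equiv), THF/DMPU, −78 °C; add 7, −78 to −50 °C, 2 h; then H2O, rt, 4 h; Et2O wash, freeze-dry, triturate with acetone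
Reagents that add atoms: n-butyllithium, [Li]CCCC (the Li of 8, 9 and 10)
Why: Ester-to-aldehyde reduction, then 1,2-addition of the propiolate C3 carbanion (a β-acylvinyl anion equivalent) under Cornforth (polar Felkin–Anh) control by the α-chlorine gives the 4,5-anti chlorohydrin (new C4 centre S), and the oxygen then displaces chloride with inversion at C5 (Williamson-type epoxide closure), so the (R)-chloride carbon becomes the (S) carbon of the trans-epoxide.

Step 4
Reactants: 10 lithium 3-[(2S,3S)-3-methyloxiran-2-yl]prop-2-ynoate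
Product: 11 lithium (2Z)-3-[(2S,3S)-3-methyloxiran-2-yl]prop-2-enoate
Conditions: H2 (1 atm), 5% Pd/CaCO3 poisoned with Pb(OAc)2, quinoline, MeOH, 0 °C, stop after 1.0 equiv H2; filter, concentrate cold
Reagents that add atoms: none
Why: Lindlar semihydrogenation delivers H2 syn on the poisoned palladium surface and stops at the (Z)-alkene, the salt form prevents acid-triggered lactonisation of the cis-epoxy acid, and the two oxirane centres are not touched.

Step 5
Reactants: 4 atromentin; 11 lithium (2Z)-3-[(2S,3S)-3-methyloxiran-2-yl]prop-2-enoate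
Product: 14 3,6-bis(4-hydroxyphenyl)-2,5-bis{[(2Z)-3-((2S,3S)-3-methyloxiran-2-yl)prop-2-enoyl]oxy}-1,4-benzoquinone (CNP0407724.1), via (2Z)-3-[(2S,3S)-3-methyloxiran-2-yl]prop-2-enoyl chloride 12 (not isolated), via atromentin bis(diisopropylethylammonium) salt 13 (not isolated)
Conditions: 11 (2.2 equiv), (COCl)2 (2.1 equiv), DMF (cat.), CH2Cl2, −20 °C, 30 min; add to 4 + i-Pr2NEt (2.0 equiv) in MeCN/CH2Cl2, −40 to 0 °C; pH 5 buffer wash
Reagents that add atoms: oxalyl chloride, O=C(Cl)C(=O)Cl (the Cl of 12, none of its atoms stay in 14); N,N-diisopropylethylamine, CCN(C(C)C)C(C)C (the cations of 13, none of its atoms stay in 14)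
Why: Acid chloride formation from the carboxylate salt under non-acidic conditions, then Schotten–Baumann-type O-acylation in which exactly two equivalents of base ionise only the two vinylogous-acid hydroxyls (pKa about 3–5), each of which takes one molecule of 12, while the phenols (pKa about 9–10) stay neutral and unreactive at low temperature without a nucleophilic catalyst, and neither the Z-alkene nor any stereocentre is touched.

**Compound list**

1 | 2,5-dihydroxy-1,4-benzoquinone | O=C1C=C(O)C(=O)C=C1O | starting material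
2 | 2,5-dioxido-3,6-bis(phenyliodonio)-1,4-benzoquinone | [O-]C1=C([I+]c2ccccc2)C(=O)C([O-])=C([I+]c2ccccc2)C1=O | intermediate
3 | phenol | Oc1ccccc1 | starting material
4 | atromentin, 2,5-dihydroxy-3,6-bis(4-hydroxyphenyl)-1,4-benzoquinone | O=C1C(O)=C(c2ccc(O)cc2)C(=O)C(O)=C1c1ccc(O)cc1 | intermediate
5 | methyl (2R)-2-chloropropanoate | C[C@@H](Cl)C(=O)OC | starting material
6 | propiolic acid | C#CC(=O)O | starting material
7 | (2R)-2-chloropropanal | C[C@@H](Cl)C=O | intermediate
8 | dilithium propiolate | [Li+].[Li+].[C-]#CC(=O)[O-] | intermediate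
9 | dilithium (4S,5R)-5-chloro-4-oxidohex-2-ynoate | C[C@@H](Cl)[C@@H]([O-])C#CC(=O)[O-].[Li+].[Li+] | intermediate
10 | lithium 3-[(2S,3S)-3-methyloxiran-2-yl]prop-2-ynoate | C[C@@H]1O[C@H]1C#CC(=O)[O-].[Li+] | intermediate
11 | lithium (2Z)-3-[(2S,3S)-3-methyloxiran-2-yl]prop-2-enoate | C[C@@H]1O[C@H]1/C=C\C(=O)[O-].[Li+] | intermediate
12 | (2Z)-3-[(2S,3S)-3-methyloxiran-2-yl]prop-2-enoyl chloride | C[C@@H]1O[C@H]1/C=C\C(Cl)=O | intermediate
13 | atromentin bis(N,N-diisopropylethylammonium) salt | [O-]C1=C(c2ccc(O)cc2)C(=O)C([O-])=C(c2ccc(O)cc2)C1=O.CC[NH+](C(C)C)C(C)C.CC[NH+](C(C)C)C(C)C | intermediate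
14 | 3,6-bis(4-hydroxyphenyl)-2,5-bis{[(2Z)-3-((2S,3S)-3-methyloxiran-2-yl)prop-2-enoyl]oxy}-1,4-benzoquinone | C[C@@H]1O[C@H]1/C=C\C(=O)OC1=C(c2ccc(O)cc2)C(=O)C(OC(=O)/C=C\[C@@H]2O[C@H]2C)=C(c2ccc(O)cc2)C1=O | target

**Step count**

Total steps: 5. Longest linear sequence: 3 (1 → 2 → 4 → 14, or 5/6 → 10 → 11 → 14).

**Steps most likely to fail, with fallbacks**

Step 2. Phenol may react at oxygen or at its ortho carbon, or the ylide may rearrange before both couplings are complete. The fallback sets out from 2 and comes back at 4. Compound 2 is cross-coupled with 4-methoxyphenylboronic acid under Pd(OAc)2 catalysis (K3PO4, aqueous dioxane, rt); zerovalent palladium formed in situ inserts into each quinone carbon–iodine bond with loss of iodobenzene. This gives 2,5-dihydroxy-3,6-bis(4-methoxyphenyl)-1,4-benzoquinone F1. BBr3 (CH2Cl2, −78 °C to rt) then cleaves the two methyl ethers to give 4.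

Step 3. The propiolate dianion may add sluggishly or with poor anti selectivity, 7 may racemise, and the salt product cannot be chromatographed. The fallback sets out from 7 and comes back at 10. Lithium (trimethylsilyl)acetylide (THF, −78 °C), a simple acetylide whose anti-selective addition to α-chloro aldehydes is well established, gives (3S,4R)-4-chloro-1-(trimethylsilyl)pent-1-yn-3-ol F2, which can be purified on silica. K2CO3 in MeOH closes the epoxide and removes silicon to give (2S,3S)-2-ethynyl-3-methyloxirane F3, handled as an Et2O solution because it is volatile. n-BuLi followed by CO2 (THF, −78 °C) puts on the carboxyl carbon last and gives 10.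

Step 5. The Z-acyl chloride 12 may cyclise onto its own epoxide or isomerise before capture, and the free phenols may be acylated. The fallback sets out from 2 and 11 and comes back at 14. Pd(OAc)2-catalysed coupling of 2 with 4-(tert-butyldimethylsilyloxy)phenylboronic acid gives 2,5-dihydroxy-3,6-bis[4-(tert-butyldimethylsilyloxy)phenyl]-1,4-benzoquinone F4. Salt 11 and 2,4,6-trichlorobenzoyl chloride (THF, 0 °C) give the milder acyl donor (2Z)-3-[(2S,3S)-3-methyloxiran-2-yl]prop-2-enoic 2,4,6-trichlorobenzoic anhydride F5. F4 and F5 with Et3N and catalytic 4-(dimethylamino)pyridine (Yamaguchi esterification) give 3,6-bis[4-(tert-butyldimethylsilyloxy)phenyl]-2,5-bis{[(2Z)-3-((2S,3S)-3-methyloxiran-2-yl)prop-2-enoyl]oxy}-1,4-benzoquinone F6. Et3N·3HF (THF, 0 °C) removes the two aryl silyl ethers to give 14.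

**Further compounds**

F1 | step 2 | 2,5-dihydroxy-3,6-bis(4-methoxyphenyl)-1,4-benzoquinone | O=C1C(O)=C(c2ccc(OC)cc2)C(=O)C(O)=C1c1ccc(OC)cc1
F2 | step 3 | (3S,4R)-4-chloro-1-(trimethylsilyl)pent-1-yn-3-ol | C[C@@H](Cl)[C@@H](O)C#C[Si](C)(C)C
F3 | step 3 | (2S,3S)-2-ethynyl-3-methyloxirane | C[C@@H]1O[C@H]1C#C
F4 | step 5 | 2,5-dihydroxy-3,6-bis[4-(tert-butyldimethylsilyloxy)phenyl]-1,4-benzoquinone | O=C1C(O)=C(c2ccc(O[Si](C)(C)C(C)(C)C)cc2)C(=O)C(O)=C1c1ccc(O[Si](C)(C)C(C)(C)C)cc1
F5 | step 5 | (2Z)-3-[(2S,3S)-3-methyloxiran-2-yl]prop-2-enoic 2,4,6-trichlorobenzoic anhydride | C[C@@H]1O[C@H]1/C=C\C(=O)OC(=O)c1c(Cl)cc(Cl)cc1Cl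
F6 | step 5 | 3,6-bis[4-(tert-butyldimethylsilyloxy)phenyl]-2,5-bis{[(2Z)-3-((2S,3S)-3-methyloxiran-2-yl)prop-2-enoyl]oxy}-1,4-benzoquinone | C[C@@H]1O[C@H]1/C=C\C(=O)OC1=C(c2ccc(O[Si](C)(C)C(C)(C)C)cc2)C(=O)C(OC(=O)/C=C\[C@@H]2O[C@H]2C)=C(c2ccc(O[Si](C)(C)C(C)(C)C)cc2)C1=O
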